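## Structural features

The target joins two 2-(2-arylethyl)chromone units: an aromatic chromone (primed locants, phenethyl chain) and a 5,6,7,8-tetrahydrochromone (unprimed locants, 4-methoxyphenethyl chain) whose γ-pyrone is fused to a cyclohexene ring through C4a=C8a. The units are held by two alkyl aryl ether bonds, C5–O7′ and C7–O6′, so that the catechol oxygens and C5–C6–C7 form a benzodioxepine that bridges the carbocycle (a bicyclo[4.3.1] core with C6 as the one-atom bridge). C5, C6, C7 and C8 are four contiguous stereocentres (5R,6S,7R,8S): the two ether bonds are necessarily cis and 1,3-diaxial, and the hydroxyls at C6 and C8 are both axial on the opposite face, each trans to its neighbours. Both aryloxy groups are β to the C4/C8a carbonyl system (C5 through C4a, C7 through C8), so an enolate at C4a or C8 can expel them, and once C6 is a ketone any such loss ends in aromatisation. The CH2 groups attached to the O-bearing carbons of both pyranone rings (C2, C8a, C2′) are vinylogously acidic and oxidisable, which makes a late C–H oxidation at C8 ambiguous. The real difficulty is twofold: two C(sp3)–O–aryl bonds must be made at secondary carbons with absolute control, and oxygen must then be placed at C6 and C8 on the face away from the bridge. That face is the one external reagents prefer, so oxygen can be delivered there directly at C8, whereas at C6 a hydride has to be forced onto the bridge side. The key step exploits the fact that C5 and C7 are the two β-carbons of a cross-conjugated cyclohexadienone with its carbonyl at C8a and an sp3 ketal carbon at C6 (a para-quinone monoketal), while O6′ and O7′ are the neighbouring hydroxyls of a catechol.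

## Logic of the disconnections

18 ⇒ 17. No skeletal bond is cut; the saturated C–C bond next to C2 is taken back to an E-alkene. With a styryl group the tetrahydrochromone unit has only one vinylogously acidic sp3 position, C8, which makes the C8 oxygenation unambiguous and gives the acyl donor no α-hydrogens. The forward step must saturate one conjugated alkene without touching the pyranone rings or the allylic C–O bonds.

17 ⇒ 15. The C6–H bond is cut (carbinol back to ketone). C6 is flanked by two bridgeheads, so the ketone cannot enolise or epimerise its neighbours. The forward hydride must arrive on the bridge face, against the intrinsic preference for attack anti to the two axial C–O bonds; the axial C8 hydroxyl, already in place, is used to block and chelate the opposite face.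

15 ⇒ 13. The C8–O bond is cut. Oxygen is wanted on the face away from the bridge, which is the open face, so an electrophilic oxygen donor acting on a C8=C8a enol ether is the natural forward step. Oxidation to a C8 ketone and reduction was not adopted, because the hydride would then have to come from the bridge face and the side-chain methylenes would compete in the oxidation. The demand is regioselective enol-ether formation without loss of the β-aryloxy group at C7.

13 ⇒ 10 ⇒ 8 + 9. The O1–C2 and C2–C3 bonds of the γ-pyrone are cut and the C6 ketone is returned to its dimethyl ketal. This reduces the tetrahydrochromone to an enolised 2-acetylcyclohexanone and an acyl chloride. The forward acyl transfer needs an enolate at the acetyl methyl group only, formed and consumed at low temperature so that neither aryloxy group is expelled.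

8 ⇒ 2 + 7. The C5–O7′ and C7–O6′ bonds are cut. This removes the dioxepine ring and both stereocentres and leaves a flat achiral dienone and a flat catechol. The forward step must pair the right oxygen with the right carbon, choose one face of the dienone, and close the seven-membered ring faster than the mono-adduct rearomatises.

2 ⇒ 1. The second ketal C–O bond is cut, which returns the dienone to a para-methoxyphenol; the forward step is an oxidative dearomatisation.

7 ⇒ 6 ⇒ 4 + 5; 4 ⇒ 3. The O1′–C2′ and C2′–C3′ bonds of the aromatic chromone are cut, giving an ortho-hydroxyacetophenone and an ester. The two hydroxyls that become O6′ and O7′ are masked as acetals that fall off in the acid that closes the pyranone.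

## Other disconnections considered

Alternative 1: The cut is C4a–C8a (carbocycle) and O1–C2 (pyranone) of the tetrahydrochromone unit. In the forward step a polyanion of an acyclic hydroxy β-diketone ester, made with an excess of a strong amide base, closes the six-membered ring by attack of the C4a carbanion on the C8a ester, and acid work-up cyclodehydrates the triketone to A1.
- In its favour: C5 to C8 are set in an open chain before any ring exists, so the C6 and C8 hydroxyls do not depend on face-selective reactions on a congested bicycle. On this point it is better than the chosen plan. Carbanion acylation of esters is also better precedented than step 5.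
- Against it: A1 is only the monomer. The dioxepine would still require two aryl ether bonds at hindered secondary carbinol carbons. The polyanion also carries an α-silyloxy ester and a β-alkoxy group that invite epimerisation and elimination.
- Comparison: on structure the chosen plan makes the bridge, the ring and two stereocentres at once, while A1 postpones the hardest bonds. On mechanism the alternative is safer in its key step but not in what follows. On step economy the chosen plan (10 steps) is clearly shorter than a stereodefined acyclic chain plus bridge construction.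

Alternative 2: The cut is C4a–C5. In the forward step a mercury-mediated (divalent mercury) Ferrier carbocyclisation converts a gluco-configured hex-5-enopyranoside carrying the chromone on O3 into A2.
- In its favour: C6, C7 and C8 come from sugar C2, C3 and C4 with the required all-trans pattern and absolute configuration. Here it is better than the chosen plan, which must create C6 and C8 by reagent control. The carbocyclisation itself is a well-established reaction, again better on precedent, and the C7–O6′ ether exists from the start.
- Against it: the chromone must be attached to a secondary sugar hydroxyl early. A2 is a β-hydroxy ketone prone to dehydration and still lacks the γ-pyrone. C5–O7′ must be closed later by a seven-membered intramolecular displacement with inversion. The protecting-group traffic is heavy and stoichiometric mercury is needed.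
- Comparison: both plans build the pyranone after the carbocycle, so they are equal on that point. On step economy the alternative is considerably longer.

Alternative 3: The cut is C6′–C7′ and C4a′–C5′, i.e. the benzene ring of the aromatic chromone. In the forward step a 2-pyrone diene carried on O5 adds on heating to a sulfonyl-substituted vinyl ether on O7; decarboxylative cycloreversion and sulfinate elimination then aromatise, closing the benzene and dioxepine rings together to give A3.
- In its favour: neither ether oxygen has to be bonded to a hindered carbon late, because both are the alcohol oxygens of a preformed monomer. All four stereocentres pre-exist, so it is better than the chosen plan on C6/C8 control. A3 is one desilylation from the target, a better endgame, and pyrone Diels–Alder benzannulation is a precedented pericyclic sequence.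
- Against it: it needs the fully oxygenated monomer of Alternative 1, differentiated at O5 and O7, plus an elaborate bicyclic diene partner. Thermal conditions endanger the allylic C5 ether, and regiochemistry rests entirely on the tether.
- Comparison: on structure it is the most convergent; on mechanism it is equal or better in precedent; on step economy it is by far the longest.

Key step: step 5

Remark (locants): unprimed locants are those of the tetrahydrochromone unit and are used for its precursors as well (C4a and C8a are the acetyl-bearing and carbonyl carbons of 2); primed locants are those of the 2-(2-phenylethyl)chromone unit; "5,7-[…chromene-7,6-diyldioxy]" means O7′ on C5 and O6′ on C7, both on one face.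
Assumption: the quinine-derived catalyst is taken to select the C5 face that leads to the (5R) series; if the sense of induction is opposite, its quinidine-derived pseudo-enantiomer would be used without other change.
Assumption: acyl chloride 9 is taken as a purchased reagent.

## Route

Step 1
Reactants: 1 1-(2-hydroxy-5-methoxyphenyl)ethanone
Product: 2 2-acetyl-4,4-dimethoxycyclohexa-2,5-dien-1-one
Conditions: PhI(OAc)2 (1.1 equiv), MeOH, 0 °C; used at once
Reagents that add atoms: methanol, CO
Why: Oxidative dearomatisation of a para-methoxyphenol by the trivalent iodine reagent: ligand exchange at iodine, attack of methanol at the methoxy-bearing para carbon and loss of iodobenzene should give the para-quinone monoketal; no stereocentre is formed.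

Step 2
Reactants: 3 1-(2,4,5-trihydroxyphenyl)ethanone
Product: 4 1-[2-hydroxy-4,5-bis(methoxymethoxy)phenyl]ethanone
Conditions: MeOCH2Cl (2.1 equiv), K2CO3, acetone, 0 °C to rt
Reagents that add atoms: chloromethyl methyl ether, COCCl
Why: Phenoxide alkylation; the 2-hydroxyl is hydrogen-bonded to the acetyl carbonyl and is the least nucleophilic, so the 4- and 5-oxygens (the future O7′ and O6′) should be protected selectively.

Step 3
Reactants: 4 1-[2-hydroxy-4,5-bis(methoxymethoxy)phenyl]ethanone; 5 methyl 3-phenylpropanoate
Product: 6 1-[2-hydroxy-4,5-bis(methoxymethoxy)phenyl]-5-phenylpentane-1,3-dione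
Conditions: NaH (3.5 equiv), THF, 0 to 65 °C; then aq. HCl to pH 4
Reagents that add atoms: none
Why: Crossed Claisen condensation of the phenoxide–enolate dianion with the ester; the β-diketone is drawn out of the equilibrium as its enolate.

Step 4
Reactants: 6 1-[2-hydroxy-4,5-bis(methoxymethoxy)phenyl]-5-phenylpentane-1,3-dione
Product: 7 6,7-dihydroxy-2-(2-phenylethyl)-4H-chromen-4-one
Conditions: conc. HCl, MeOH, 60 °C
Reagents that add atoms: none
Why: Acid-catalysed cyclodehydration of the ortho-hydroxyaryl β-diketone to the chromone, with cleavage of both methoxymethyl acetals in the same medium.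

Step 5
Reactants: 2 2-acetyl-4,4-dimethoxycyclohexa-2,5-dien-1-one; 7 6,7-dihydroxy-2-(2-phenylethyl)-4H-chromen-4-one
Product: 8 1-{(5R,7S)-8a-hydroxy-6,6-dimethoxy-5,7-[4-oxo-2-(2-phenylethyl)-4H-chromene-7,6-diyldioxy]cyclohex-4a(8a)-en-4a-yl}ethanone
Conditions: 3-{[3,5-bis(trifluoromethyl)phenyl]amino}-4-{[(8α,9S)-6′-methoxycinchonan-9-yl]amino}cyclobut-3-ene-1,2-dione (10 mol %), CH2Cl2/THF (5:1), 4 Å molecular sieves, −30 to 0 °C
Reagents that add atoms: none
Why: Proposed new method: the quinuclidine nitrogen of the bifunctional catalyst should ionise the more acidic 7′-hydroxyl (para to the C4a′ acyl carbon) while the squaramide N–H groups bind the C8a carbonyl/acetyl pair of 2, so that the phenoxide adds to C5, the β-carbon activated by both carbonyls, and the adduct is held as a hydrogen-bonded enolised β-diketone; the closest known reaction types are amine–squaramide-catalysed enantioselective oxa-Michael additions of phenols and double hetero-Michael additions of dinucleophiles to cross-conjugated cyclohexadienones and quinone monoketals. The 6′-hydroxyl then adds to C7 of the remaining enone and C8 is protonated, a 7-exo-trig oxa-Michael closure that forms the dioxepine ring. The configuration at C5 is set by the catalyst, which selects one enantiotopic face of the planar dienone in the first, intermolecular addition. The configuration at C7 is set by the substrate: the tether from C5 can reach C7 only on the face that already carries O7′, so only the cis, diaxially bridged bicycle can form. The step needs the orientation O7′ to C5 and O6′ to C7 and chemoselectivity over rearomatisation of the mono-adduct by loss of methanol; the first is secured by pairing the more acidic phenol with the doubly activated β-carbon, the second by aprotic, weakly basic conditions at low temperature, under which C5–H is not acidic and the ketal is not ionised. Both additions are reversible, but an aryloxide expelled from one carbon stays tethered through the other and can return only to the same face, so partial reversal should not erode the configuration of 8.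

Step 6
Reactants: 8 1-{(5R,7S)-8a-hydroxy-6,6-dimethoxy-5,7-[4-oxo-2-(2-phenylethyl)-4H-chromene-7,6-diyldioxy]cyclohex-4a(8a)-en-4a-yl}ethanone; 9 (E)-3-(4-methoxyphenyl)prop-2-enoyl chloride
Product: 10 (5R,7S)-4a-acetyl-6,6-dimethoxy-5,7-[4-oxo-2-(2-phenylethyl)-4H-chromene-7,6-diyldioxy]cyclohex-4a(8a)-en-8a-yl (E)-3-(4-methoxyphenyl)prop-2-enoate
Conditions: Et3N (1.3 equiv), 4-(dimethylamino)pyridine (5 mol %), CH2Cl2, −20 to 0 °C
Reagents that add atoms: none
Why: O-Acylation of the enolised β-diketone through the acylpyridinium ion; the ring enol oxygen, part of the endocyclic tetrasubstituted enol, should be the acylated site, and acyl shuttling between the two oxygens converges on this conjugated isomer. The cinnamoyl group has no α-hydrogens, and the amine base at low temperature should not drive the diketonate into retro-Michael cleavage.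

Step 7
Reactants: 10 (5R,7S)-4a-acetyl-6,6-dimethoxy-5,7-[4-oxo-2-(2-phenylethyl)-4H-chromene-7,6-diyldioxy]cyclohex-4a(8a)-en-8a-yl (E)-3-(4-methoxyphenyl)prop-2-enoate
Product: 13 (5R,7S)-2-[(E)-2-(4-methoxyphenyl)ethenyl]-5,7-[4-oxo-2-(2-phenylethyl)-4H-chromene-7,6-diyldioxy]-7,8-dihydro-4H-chromene-4,6(5H)-dione, via triketone 11 (not isolated), via ketal pyranone 12 (not isolated)
Conditions: LiN(SiMe3)2 (2.5 equiv), THF, −78 °C, 30 min; CF3CO2H quench; then CF3CO2H/H2O (9:1), CH2Cl2, 25 to 40 °C
Reagents that add atoms: water, O
Why: Baker–Venkataraman rearrangement: the kinetic enolate of the acetyl methyl group attacks the neighbouring enol ester carbonyl through a six-membered transition state to give triketone 11, which acid cyclodehydrates to the γ-pyrone as in the classical 2-styrylchromone synthesis. The aqueous acid then hydrolyses the dimethyl ketal, which cannot eliminate because C5 and C7 are bridgeheads; the bridge also keeps both stereocentres from epimerising.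

Step 8
Reactants: 13 (5R,7S)-2-[(E)-2-(4-methoxyphenyl)ethenyl]-5,7-[4-oxo-2-(2-phenylethyl)-4H-chromene-7,6-diyldioxy]-7,8-dihydro-4H-chromene-4,6(5H)-dione
Product: 15 (5R,7S,8S)-8-hydroxy-2-[(E)-2-(4-methoxyphenyl)ethenyl]-5,7-[4-oxo-2-(2-phenylethyl)-4H-chromene-7,6-diyldioxy]-7,8-dihydro-4H-chromene-4,6(5H)-dione, via silyl trienol ether 14 (not isolated)
Conditions: t-BuMe2SiOTf (1.05 equiv), Et3N, CH2Cl2, −78 °C; then dimethyldioxirane, acetone, −78 to −40 °C; aq. NH4Cl
Reagents that add atoms: dimethyldioxirane, CC1(C)OO1
Why: Vinylogous Rubottom oxidation: silylation of the more basic monocyclic-type pyranone carbonyl (the benzo-fused chromone carbonyl is far less basic) gives a 4-silyloxypyrylium ion whose only acidic sp3 position is C8, so the amine should form the C8=C8a trienol ether 14 without a free carbanion that could expel O6′. The dioxirane should attack this electron-rich double bond from the lower face, anti to the axial C7–O6′ bond and away from the arene bridge, placing the new C8–O bond axial and trans to C7 (8S); aqueous work-up returns the pyranone.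

Step 9
Reactants: 15 (5R,7S,8S)-8-hydroxy-2-[(E)-2-(4-methoxyphenyl)ethenyl]-5,7-[4-oxo-2-(2-phenylethyl)-4H-chromene-7,6-diyldioxy]-7,8-dihydro-4H-chromene-4,6(5H)-dione
Product: 17 (5R,6S,7R,8S)-6,8-dihydroxy-2-[(E)-2-(4-methoxyphenyl)ethenyl]-5,7-[4-oxo-2-(2-phenylethyl)-4H-chromene-7,6-diyldioxy]-5,6,7,8-tetrahydro-4H-chromen-4-one, via 8-O-diethylborinate 16 (not isolated)
Conditions: Et2BOMe (1.2 equiv), THF/MeOH (4:1), −78 °C; then NaBH4, −78 °C; MeOH, evaporation
Reagents that add atoms: none
Why: Narasaka–Prasad syn-reduction of a β-hydroxy ketone: the borinate on the axial C8 oxygen lies across the lower face of C6 and binds the carbonyl oxygen increasingly as C6 pyramidalises toward it, so external borohydride should be left only the upper face, between the two ether oxygens. This gives the axial 6-hydroxyl, cis to the 8-hydroxyl and trans to both aryloxy groups (6S); the vinylogous ester carbonyls are not reduced at this temperature.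

Step 10
Reactants: 17 (5R,6S,7R,8S)-6,8-dihydroxy-2-[(E)-2-(4-methoxyphenyl)ethenyl]-5,7-[4-oxo-2-(2-phenylethyl)-4H-chromene-7,6-diyldioxy]-5,6,7,8-tetrahydro-4H-chromen-4-one
Product: 18 (5R,6S,7R,8S)-6,8-dihydroxy-2-[2-(4-methoxyphenyl)ethyl]-5,7-[4-oxo-2-(2-phenylethyl)-4H-chromene-7,6-diyldioxy]-5,6,7,8-tetrahydro-4H-chromen-4-one, (+)-4′-methoxyaquisinenone G
Conditions: H2 (1 atm), 10% Pd/C, EtOAc, rt, monitored to one equivalent of uptake
Reagents that add atoms: none
Why: Heterogeneous hydrogenation of the disubstituted styryl double bond, as in the conversion of 2-styrylchromones into 2-(2-phenylethyl)chromones; the pyranone double bonds are trisubstituted vinylogous esters and should resist, and there is no benzyl-type protecting group to cleave.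

## Compound list

1 | 1-(2-hydroxy-5-methoxyphenyl)ethanone | COc1ccc(O)c(C(C)=O)c1 | starting material
2 | 2-acetyl-4,4-dimethoxycyclohexa-2,5-dien-1-one | CC(=O)C1=CC(OC)(OC)C=CC1=O | intermediate
3 | 1-(2,4,5-trihydroxyphenyl)ethanone | CC(=O)c1cc(O)c(O)cc1O | starting material
4 | 1-[2-hydroxy-4,5-bis(methoxymethoxy)phenyl]ethanone | CC(=O)c1cc(OCOC)c(OCOC)cc1O | intermediate
5 | methyl 3-phenylpropanoate | COC(=O)CCc1ccccc1 | starting material
6 | 1-[2-hydroxy-4,5-bis(methoxymethoxy)phenyl]-5-phenylpentane-1,3-dione | O=C(CC(=O)CCc1ccccc1)c1cc(OCOC)c(OCOC)cc1O | intermediate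
7 | 6,7-dihydroxy-2-(2-phenylethyl)-4H-chromen-4-one | O=c1cc(CCc2ccccc2)oc2cc(O)c(O)cc12 | intermediate
8 | (5R,7S)-bridged enol β-diketone with C6 dimethyl ketal (acetyl on C4a, enol OH on C8a, O7′ on C5, O6′ on C7) | CC(=O)C3=C(O)C[C@@H]2Oc4cc5c(=O)cc(CCc6ccccc6)oc5cc4O[C@H]3C2(OC)OC | intermediate
9 | (E)-3-(4-methoxyphenyl)prop-2-enoyl chloride | COc1ccc(/C=C/C(Cl)=O)cc1 | starting material
10 | 8a-O-[(E)-4-methoxycinnamoyl] enol ester of 8, (5R,7S) | CC(=O)C3=C(OC(=O)/C=C/c7ccc(OC)cc7)C[C@@H]2Oc4cc5c(=O)cc(CCc6ccccc6)oc5cc4O[C@H]3C2(OC)OC | intermediate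
11 | (5R,7S)-triketone: (E)-5-(4-methoxyphenyl)-1-(bridged enol ring of 8)pent-4-ene-1,3-dione | COc1ccc(/C=C/C(=O)CC(=O)C3=C(O)C[C@@H]2Oc4cc5c(=O)cc(CCc6ccccc6)oc5cc4O[C@H]3C2(OC)OC)cc1 | intermediate (not isolated)
12 | (5R,7S)-6,6-dimethoxy-2-[(E)-2-(4-methoxyphenyl)ethenyl]-5,7-[4-oxo-2-(2-phenylethyl)-4H-chromene-7,6-diyldioxy]-5,6,7,8-tetrahydro-4H-chromen-4-one | COc1ccc(/C=C/c2cc(=O)c3c(o2)C[C@@H]2Oc4cc5c(=O)cc(CCc6ccccc6)oc5cc4O[C@H]3C2(OC)OC)cc1 | intermediate (not isolated)
13 | (5R,7S)-2-[(E)-2-(4-methoxyphenyl)ethenyl]-5,7-[4-oxo-2-(2-phenylethyl)-4H-chromene-7,6-diyldioxy]-7,8-dihydro-4H-chromene-4,6(5H)-dione | COc1ccc(/C=C/c2cc(=O)c3c(o2)C[C@@H]2Oc4cc5c(=O)cc(CCc6ccccc6)oc5cc4O[C@H]3C2=O)cc1 | intermediate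
14 | (5R,7S)-4-O-(tert-butyldimethylsilyl) trienol ether of 13 (double bonds C2=C3, C4=C4a, C8a=C8) | COc1ccc(/C=C/C2=CC(O[Si](C)(C)C(C)(C)C)=C3C(O2)=C[C@@H]2Oc4cc5c(=O)cc(CCc6ccccc6)oc5cc4O[C@H]3C2=O)cc1 | intermediate (not isolated)
15 | (5R,7S,8S)-8-hydroxy-2-[(E)-2-(4-methoxyphenyl)ethenyl]-5,7-[4-oxo-2-(2-phenylethyl)-4H-chromene-7,6-diyldioxy]-7,8-dihydro-4H-chromene-4,6(5H)-dione | COc1ccc(/C=C/c2cc(=O)c3c(o2)[C@@H](O)[C@@H]2Oc4cc5c(=O)cc(CCc6ccccc6)oc5cc4O[C@H]3C2=O)cc1 | intermediate
16 | 8-O-diethylboryl derivative of 15, (5R,7S,8S) | COc1ccc(/C=C/c2cc(=O)c3c(o2)[C@@H](OB(CC)CC)[C@@H]2Oc4cc5c(=O)cc(CCc6ccccc6)oc5cc4O[C@H]3C2=O)cc1 | intermediate (not isolated)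
17 | (5R,6S,7R,8S)-6,8-dihydroxy-2-[(E)-2-(4-methoxyphenyl)ethenyl]-5,7-[4-oxo-2-(2-phenylethyl)-4H-chromene-7,6-diyldioxy]-5,6,7,8-tetrahydro-4H-chromen-4-one | COc1ccc(/C=C/c2cc(=O)c3c(o2)[C@@H](O)[C@@H]2Oc4cc5c(=O)cc(CCc6ccccc6)oc5cc4O[C@H]3[C@@H]2O)cc1 | intermediate
18 | (+)-4′-methoxyaquisinenone G, (5R,6S,7R,8S)-6,8-dihydroxy-2-[2-(4-methoxyphenyl)ethyl]-5,7-[4-oxo-2-(2-phenylethyl)-4H-chromene-7,6-diyldioxy]-5,6,7,8-tetrahydro-4H-chromen-4-one | COc1ccc(CCc2cc(=O)c3c(o2)[C@@H](O)[C@@H]2Oc4cc5c(=O)cc(CCc6ccccc6)oc5cc4O[C@H]3[C@@H]2O)cc1 | target

## Step count and least certain steps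

Total: 10 steps. Longest linear sequence: 9 steps (3 → 4 → 6 → 7 → 8 → 10 → 13 → 15 → 17 → 18); step 1 is a one-step branch.

Step 5 (Proposed new method).
- Most likely failure: the first addition reverses and the mono-adduct rearomatises by loss of methanol faster than the seven-membered closure; enantioselectivity may also be eroded by reversible addition under the basic catalyst, or the 6′-hydroxyl may compete in the first addition.
- Fallback, from 2 and 7 back to 8: a two-stage racemic sequence built from precedented reaction types. The mono-caesium 7′-phenoxide of 7 (Cs2CO3, 1 equiv, MeCN, 0 °C) is added to 2 in a base-mediated conjugate addition to a doubly activated enone, giving the racemic mono-adduct F1. 1,8-Diazabicyclo[5.4.0]undec-7-ene in THF should then close the ring by intramolecular oxa-Michael addition, giving 8 together with its mirror-image bridged diketone F2. Chromatography on a chiral stationary phase returns the route to 8.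

Step 8.
- Most likely failure: ionisation of the C7 aryloxy group from the electron-rich trienol ether (ring opening followed by aromatisation), silylation and enolisation of the aromatic chromone unit as well, or over-oxidation by the dioxirane.
- Fallback, from 12 back to 15: oxygen enters as an epoxide that is opened with inversion at C7. Compound 12 is isolated by running the acid stage of step 7 with anhydrous CF3CO2H. With t-BuOOH and 1,8-diazabicyclo[5.4.0]undec-7-ene in THF, deliberate E1cB opening should give the ring-opened phenol F3. Weitz–Scheffer epoxidation of its C7=C8 bond, on the face opposite the C5 aryloxy group, should give the epoxide F4. The tethered 6′-phenoxide then opens F4 at C7 in a 7-exo, trans-diaxial manner to the 8-hydroxy ketal F5. Aqueous CF3CO2H unmasks the C6 ketone and rejoins the route at 15.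

Step 9.
- Most likely failure: hydride delivery to the lower face, anti to both axial C–O bonds (the intrinsically preferred trajectory), if boron binding to the carbonyl is incomplete; this would give the C6 epimer.
- Fallback, from 15 back to 17: a sequence in which either facial outcome converges. Boc2O with 4-(dimethylamino)pyridine gives the 8-O-tert-butyl carbonate F6. NaBH4/CeCl3·7H2O in MeOH at −40 °C is then allowed to follow the intrinsic bias and give the C6-epimeric alcohol F7. Tf2O/pyridine converts F7 into the triflate F8, which should be displaced from the lower face by the carbonyl oxygen of the 1,3-diaxial carbonate, with loss of the tert-butyl group, to give the 6,8-cyclic carbonate F9. K2CO3 in MeOH releases 17. Any material reduced from the upper face carries the axial 6-hydroxyl already and is converted into 17 by the same methanolysis.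

Step 7.
- Most likely failure: base-induced retro-oxa-Michael cleavage (expulsion of the C5 or C7 aryloxide from the diketonate or from a C8 dienolate), leading to fragmentation; acyl transfer from the wrong enol ester regioisomer is also possible.
- Fallback, from 8 back to 11: a non-basic C-acylation. Me3SiOTf (2.2 equiv) and Et3N in Et2O at 0 °C convert 8 into its bis(trimethylsilyl) dienol ether F10. Mukaiyama-type acylation of the terminal carbon of F10 with 9 in CH2Cl2 (−78 to 0 °C), followed by aqueous work-up, should give triketone 11, which is carried through the acid stage of step 7 to 13.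

## Further compounds

F1 | step 5 | racemic mono-adduct: 2-acetyl-3-hydroxy-5-[6-hydroxy-4-oxo-2-(2-phenylethyl)-4H-chromen-7-yloxy]-4,4-dimethoxycyclohexa-2,... enol form (C5–O7′ only; racemate) | CC(=O)C1=C(O)C=CC(OC)(OC)C1Oc1cc2oc(CCc3ccccc3)cc(=O)c2cc1O
F2 | step 5 | enantiomer of 8, (5S,7R) | CC(=O)C3=C(O)C[C@H]2Oc4cc5c(=O)cc(CCc6ccccc6)oc5cc4O[C@@H]3C2(OC)OC
F3 | step 8 | (5R)-5-[6-hydroxy-4-oxo-2-(2-phenylethyl)-4H-chromen-7-yloxy]-6,6-dimethoxy-2-[(E)-2-(4-methoxyphenyl)ethenyl]-5,6-dihydro-4H-chromen-4-one | COc1ccc(/C=C/c2cc(=O)c3c(o2)C=CC(OC)(OC)[C@@H]3Oc2cc3oc(CCc4ccccc4)cc(=O)c3cc2O)cc1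
F4 | step 8 | 7,8-epoxide of F3, epoxide oxygen anti to the C5 aryloxy group | COc1ccc(/C=C/c2cc(=O)c3c(o2)[C@H]4O[C@H]4C(OC)(OC)[C@@H]3Oc2cc3oc(CCc4ccccc4)cc(=O)c3cc2O)cc1
F5 | step 8 | (5R,7S,8S)-8-hydroxy-6,6-dimethoxy-2-[(E)-2-(4-methoxyphenyl)ethenyl]-5,7-[4-oxo-2-(2-phenylethyl)-4H-chromene-7,6-diyldioxy]-5,6,7,8-tetrahydro-4H-chromen-4-one | COc1ccc(/C=C/c2cc(=O)c3c(o2)[C@@H](O)[C@@H]2Oc4cc5c(=O)cc(CCc6ccccc6)oc5cc4O[C@H]3C2(OC)OC)cc1
F6 | step 9 | 8-O-tert-butoxycarbonyl derivative of 15 | COc1ccc(/C=C/c2cc(=O)c3c(o2)[C@@H](OC(=O)OC(C)(C)C)[C@@H]2Oc4cc5c(=O)cc(CCc6ccccc6)oc5cc4O[C@H]3C2=O)cc1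
F7 | step 9 | C6-epimeric alcohol (6-OH cis to both aryloxy groups) with 8-O-tert-butoxycarbonyl group | COc1ccc(/C=C/c2cc(=O)c3c(o2)[C@@H](OC(=O)OC(C)(C)C)[C@@H]2Oc4cc5c(=O)cc(CCc6ccccc6)oc5cc4O[C@H]3[C@H]2O)cc1
F8 | step 9 | 6-O-trifluoromethanesulfonate of F7 | COc1ccc(/C=C/c2cc(=O)c3c(o2)[C@@H](OC(=O)OC(C)(C)C)[C@@H]2Oc4cc5c(=O)cc(CCc6ccccc6)oc5cc4O[C@H]3[C@H]2OS(=O)(=O)C(F)(F)F)cc1
F9 | step 9 | 6,8-O-carbonyl (cyclic carbonate) derivative of 17 | COc1ccc(/C=C/c2cc(=O)c3c(o2)[C@H]4OC(=O)O[C@@H]5[C@H]4Oc6cc7c(=O)cc(CCc8ccccc8)oc7cc6O[C@H]35)cc1
F10 | step 7 | bis(trimethylsilyl) dienol ether of 8 (CH2=C(OSiMe3) on C4a, OSiMe3 on C8a), (5R,7S) | C=C(O[Si](C)(C)C)C3=C(O[Si](C)(C)C)C[C@@H]2Oc4cc5c(=O)cc(CCc6ccccc6)oc5cc4O[C@H]3C2(OC)OC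
A1 | alternative 1 | 5-hydroxy-7-(4-methoxybenzyloxy)-6,8-bis(tert-butyldimethylsilyloxy)-2-[2-(4-methoxyphenyl)ethyl]-5,6,7,8-tetrahydro-4H-chromen-4-one, C5–C8 configured as in 18 | COc1ccc(CCc2cc(=O)c3c(o2)[C@@H](O[Si](C)(C)C(C)(C)C)[C@H](OCc4ccc(OC)cc4)[C@@H](O[Si](C)(C)C(C)(C)C)[C@@H]3O)cc1
A2 | alternative 2 | 3-{[7-(allyloxy)-4-oxo-2-(2-phenylethyl)-4H-chromen-6-yl]oxy}-2,4-bis(tert-butyldimethylsilyloxy)-5-hydroxycyclohexanone, configured as in the SMILES | C1C(=O)[C@@H](O[Si](C)(C)C(C)(C)C)[C@H](Oc2cc3c(=O)cc(CCc4ccccc4)oc3cc2OCC=C)[C@@H](O[Si](C)(C)C(C)(C)C)[C@H]1O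
A3 | alternative 3 | 6,8-bis-O-(tert-butyldimethylsilyl) ether of 18 | COc1ccc(CCc2cc(=O)c3c(o2)[C@@H](O[Si](C)(C)C(C)(C)C)[C@@H]2Oc4cc5c(=O)cc(CCc6ccccc6)oc5cc4O[C@H]3[C@@H]2O[Si](C)(C)C(C)(C)C)cc1
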